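**Retrosynthetic overview**

1. Locants (hydroazulene): C1 = quaternary ring-fusion carbon with the methyl, C2–C3, C4 = isopropyl carbinol, C5 = ring-fusion CH, C6 = anisoyloxy CH, C7=C8(Me), C9 = ketone, C10 = secondary carbinol; β = face of the C1 methyl.
2. Enabling feature: in the seven-membered ring, C6(O)–C7=C8(Me)–C9(O) is a 2-oxyfuran (4-methylbutenolide) in disguise, and C10–C1–C5 is a 1,3-dipole across quaternary C1 (oxocarbenium at C10, enolate at C5 while C4 is a ketone), i.e. a donor–acceptor cyclopropane.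
3. Key disconnection: C9–C10 and C5–C6 by a Lewis-acid formal (4+3) annulation of cyclopropane 9 with silyloxyfuran 11. The five-membered ring is made first (asymmetric carbenoid cyclopropanation sets C1), the seven-membered ring second, as an oxygen-bridged silyl ketal.
4. A sulfonyl group on C5 activates the cyclopropane; its reductive removal sets H-5 (trans fusion), and isopropyl addition then sets C4.
5. The annulation delivers C6 at the ketone and C9 at the alcohol level; oxidation at C9 and hydroxyl-directed reduction at C6 exchange them before anisoylation and desilylation.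

Key step: step 7

Assumption: both epimers of 9 at the silyloxy-bearing cyclopropane carbon ionise to the same oxocarbenium ion, so the E/Z mixture of enol ether 5 is carried through unseparated.

**Route**

Step 1
Reactants: 1 propanal, 2 methyl acrylate
Product: 4 methyl 4-methyl-5-oxopentanoate (racemic), via 1-(prop-1-en-1-yl)pyrrolidine 3 (not isolated)
Conditions: pyrrolidine, K2CO3, 0 °C; then 2, MeCN, reflux; AcOH, H2O
Reagents that add atoms: none
Why: Stork enamine Michael addition to the acrylate; the new stereocentre is racemic and is erased in step 2.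

Step 2
Reactants: 4 methyl 4-methyl-5-oxopentanoate
Product: 5 methyl 4-methyl-5-[(triisopropylsilyl)oxy]pent-4-enoate (E/Z mixture)
Conditions: TIPSOTf, Et3N, CH2Cl2, 0 °C
Reagents that add atoms: triisopropylsilyl trifluoromethanesulfonate, CC(C)[Si](C(C)C)(C(C)C)OS(=O)(=O)C(F)(F)F
Why: Soft enolisation and O-silylation of the aldehyde should give the silyl enol ether, the ester being far less readily enolised.

Step 3
Reactants: 5 silyl enol ether ester, 6 methyl phenyl sulfone
Product: 7 6-methyl-1-(phenylsulfonyl)-7-[(triisopropylsilyl)oxy]hept-6-en-2-one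
Conditions: 6 (2.2 equiv), n-BuLi (2.2 equiv), THF, −78 °C; then 5, −78 → 0 °C; NH4Cl (aq)
Reagents that add atoms: none
Why: Claisen-type acylation of the α-sulfonyl carbanion by the methyl ester; the second equivalent of carbanion deprotonates the β-keto sulfone and prevents over-addition.

Step 4
Reactants: 7 β-keto sulfone
Product: 8 1-diazo-6-methyl-1-(phenylsulfonyl)-7-[(triisopropylsilyl)oxy]hept-6-en-2-one
Conditions: 4-acetamidobenzenesulfonyl azide, Et3N, MeCN, 0 °C → rt
Reagents that add atoms: 4-acetamidobenzenesulfonyl azide, CC(=O)Nc1ccc(cc1)S(=O)(=O)N=[N+]=[N-]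
Why: Regitz diazo transfer to the doubly activated methylene group.

Step 5
Reactants: 8 α-diazo-β-keto sulfone
Product: 9 (1S,5R)-5-methyl-1-(phenylsulfonyl)-6-[(triisopropylsilyl)oxy]bicyclo[3.1.0]hexan-2-one (both C6 epimers)
Conditions: CuOTf·0.5C6H6 (10 mol %), (S,S)-2,2′-isopropylidenebis(4-tert-butyl-2-oxazoline) (12 mol %; the antipode if the facial sense proves opposite), toluene, 50 °C
Reagents that add atoms: none
Why: Enantioselective intramolecular cyclopropanation by a monovalent copper carbenoid, a reaction type established for α-diazo-β-keto sulfones; the chiral ligand should set the quaternary methyl-bearing carbon (C1 of the target), the ring fusion is necessarily cis, and the silyloxy carbon reflects the alkene geometry.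

Step 6
Reactants: 10 4-methylfuran-2(5H)-one
Product: 11 tert-butyl(dimethyl)[(4-methylfuran-2-yl)oxy]silane
Conditions: TBSOTf, Et3N, CH2Cl2, 0 °C
Reagents that add atoms: tert-butyldimethylsilyl trifluoromethanesulfonate, CC(C)(C)[Si](C)(C)OS(=O)(=O)C(F)(F)F
Why: O-Silylation of the butenolide dienolate gives the aromatic 2-silyloxyfuran.

Step 7
Reactants: 9 donor–acceptor cyclopropane, 11 silyloxyfuran
Product: 13 cis-fused tricyclic silyl ketal (6α,9α-epoxy, 6β-OTBS, 5β-SO2Ph, 10β-OTIPS, 1β,8-dimethyl, 7-ene, 4-one), via silyloxycarbenium sulfonyl-enolate zwitterion 12 (not isolated)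
Conditions: Sc(OTf)3 (10 mol %), 4 Å MS, CH2Cl2, −40 → 0 °C
Reagents that add atoms: none
Why: Proposed new method: Sc(OTf)3 chelates the β-keto sulfone and cleaves the cyclopropane bond between the sulfonyl-bearing and the silyloxy-bearing carbon to zwitterion 12 (both epimers of 9 converge); the furan attacks the oxocarbenium carbon C10 through its free α-carbon (vinylogous Mukaiyama mode), and the chelated enolate carbon C5 then adds to the silyloxy-substituted furanium carbon C6 before silyl loss. The closest known reactions are the Lewis-acid (4+3) annulations of donor–acceptor cyclopropanes with 1,3-dienes, silyl dienol ethers and isobenzofurans and the opening of such cyclopropanes by silyl enol ethers; an alkoxy-donor bicyclic cyclopropane has not been combined with a 2-silyloxyfuran in this way. The second bond closes the cycloheptene ring 7-exo-trig (and with it the oxane ring of the 8-oxabicyclo[3.2.1]octene, 6-endo-trig), necessarily on the face of C5 that carries the C1–C10 bond. C10 should be set by Felkin–Anh attack anti to the enolate carbon of the contact ion pair with the angular methyl as the small group; the bridge carbons C9 and C6 by a chair-like closure that keeps OTIPS and C2 equatorial and so places the oxygen bridge anti to the methyl group; C9 and C6 later become trigonal and C5 is reset in step 8. The step needs γ-attack of the furan (secured by the silyloxy group) and 1,2- rather than 1,4-closure, i.e. (4+3) rather than (3+2), which the methyl group on the conjugate carbon of the furanium ion and the congestion of a quaternary–quaternary bond should secure.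

Step 8
Reactants: 13 tricyclic sulfone
Product: 15 trans-fused ketone (5α-H; bridged silyl ketal intact), via diiodosamarium enolate 14 (not isolated)
Conditions: SmI2 (2.5 equiv), THF/MeOH, −78 °C
Reagents that add atoms: none
Why: Reductive desulfonylation of the β-keto sulfone by electron transfer from divalent samarium gives the C5 enolate regiospecifically; kinetic protonation by methanol on the exo face (syn to the oxygen bridge, anti to the angular methyl) should give the trans ring fusion.

Step 9
Reactants: 15 trans-fused ketone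
Product: 16 tertiary alcohol (4β-OH, 4α-isopropyl)
Conditions: iPrMgCl, CeCl3, THF, −78 → −40 °C
Reagents that add atoms: isopropylmagnesium chloride, CC(C)[Mg]Cl
Why: Organocerium 1,2-addition suppresses enolisation and β-elimination; attack anti to the angular methyl and to the C6 substituent (α face) should give the 4β-alcohol.

Step 10
Reactants: 16 bridged silyl ketal
Product: 17 4β,9α-dihydroxy-6-oxo enone (10β-OTIPS; in equilibrium with its bridged hemiketal)
Conditions: AcOH/THF/H2O (3:1:1), rt
Reagents that add atoms: none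
Why: Acidic hydrolysis of the silyl ketal, far more labile than the hindered secondary TIPS ether, unveils the C6 ketone and the C9 hydroxyl.

Step 11
Reactants: 17 hydroxy enone
Product: 18 4β-hydroxy-6,9-dione (ene-dione)
Conditions: Dess–Martin periodinane, NaHCO3, CH2Cl2, 0 °C → rt
Reagents that add atoms: none
Why: Dess–Martin oxidation of the only secondary alcohol (through the open hydroxy ketone form) gives the C9 ketone and removes the C9 stereocentre; the tertiary alcohol is inert.

Step 12
Reactants: 18 ene-dione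
Product: 19 4β,6α-diol-9-one
Conditions: Me4NBH(OAc)3, MeCN/AcOH, −30 °C
Reagents that add atoms: none
Why: Evans–Saksena hydroxyl-directed reduction: boron bound to the C4 hydroxyl delivers hydride to the β face of C6 only, giving the anti-1,3-diol (6α-OH) and leaving the C9 ketone, which has no free neighbouring hydroxyl.

Step 13
Reactants: 19 diol
Product: 20 6α-(4-methoxybenzoate) (10β-OTIPS)
Conditions: 4-methoxybenzoyl chloride, DMAP, Et3N, CH2Cl2, 0 °C → rt
Reagents that add atoms: 4-methoxybenzoyl chloride, COc1ccc(cc1)C(Cl)=O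
Why: DMAP-catalysed acylation (nucleophilic acyl-transfer catalysis) should esterify the secondary allylic alcohol selectively over the tertiary one.

Step 14
Reactants: 20 silyl ether
Product: 21 target
Conditions: HF·pyridine, pyridine/THF, 0 °C → rt
Reagents that add atoms: none
Why: Fluoride-mediated desilylation under buffered, non-basic conditions should spare the γ-acyloxy enone and the tertiary alcohol.

**Compound list**

1 | propanal | CCC=O | starting material
2 | methyl acrylate | C=CC(=O)OC | starting material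
3 | 1-(prop-1-en-1-yl)pyrrolidine | C/C=C/N1CCCC1 | intermediate (not isolated)
4 | methyl 4-methyl-5-oxopentanoate (racemic) | O=CC(C)CCC(=O)OC | intermediate
5 | methyl 4-methyl-5-[(triisopropylsilyl)oxy]pent-4-enoate (E/Z) | CC(=CO[Si](C(C)C)(C(C)C)C(C)C)CCC(=O)OC | intermediate
6 | methyl phenyl sulfone | CS(=O)(=O)c1ccccc1 | starting material
7 | 6-methyl-1-(phenylsulfonyl)-7-[(triisopropylsilyl)oxy]hept-6-en-2-one | CC(=CO[Si](C(C)C)(C(C)C)C(C)C)CCC(=O)CS(=O)(=O)c1ccccc1 | intermediate
8 | 1-diazo-6-methyl-1-(phenylsulfonyl)-7-[(triisopropylsilyl)oxy]hept-6-en-2-one | CC(=CO[Si](C(C)C)(C(C)C)C(C)C)CCC(=O)C(=[N+]=[N-])S(=O)(=O)c1ccccc1 | intermediate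
9 | (1S,5R)-5-methyl-1-(phenylsulfonyl)-6-[(triisopropylsilyl)oxy]bicyclo[3.1.0]hexan-2-one (C6 epimers) | C[C@]12CCC(=O)[C@@]1(S(=O)(=O)c1ccccc1)C2O[Si](C(C)C)(C(C)C)C(C)C | intermediate
10 | 4-methylfuran-2(5H)-one | CC1=CC(=O)OC1 | starting material
11 | tert-butyl(dimethyl)[(4-methylfuran-2-yl)oxy]silane | Cc1coc(O[Si](C)(C)C(C)(C)C)c1 | intermediate
12 | ring-opened silyloxycarbenium / sulfonyl-enolate zwitterion | C[C@]1(C=[O+][Si](C(C)C)(C(C)C)C(C)C)CCC(=O)[C-]1S(=O)(=O)c1ccccc1 | intermediate (not isolated)
13 | cis-fused tricyclic silyl ketal: 6α,9α-epoxy-6β-(TBS-oxy)-5β-(phenylsulfonyl)-10β-(TIPS-oxy)-1β,8-dimethylhydroazul-7-en-4-one | C[C@]12CCC(=O)[C@@]1(S(=O)(=O)c1ccccc1)[C@]1(O[Si](C)(C)C(C)(C)C)C=C(C)[C@@H](O1)[C@@H]2O[Si](C(C)C)(C(C)C)C(C)C | intermediate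
14 | diiodosamarium enolate of 15 | C[C@]12CCC(O[Sm](I)I)=C1[C@]1(O[Si](C)(C)C(C)(C)C)C=C(C)[C@@H](O1)[C@@H]2O[Si](C(C)C)(C(C)C)C(C)C | intermediate (not isolated)
15 | trans-fused ketone: as 13, with 5α-H in place of the sulfonyl group | C[C@]12CCC(=O)[C@@H]1[C@]1(O[Si](C)(C)C(C)(C)C)C=C(C)[C@@H](O1)[C@@H]2O[Si](C(C)C)(C(C)C)C(C)C | intermediate
16 | tertiary alcohol: as 15, with 4β-hydroxy-4α-isopropyl | C[C@]12CC[C@@](O)(C(C)C)[C@@H]1[C@]1(O[Si](C)(C)C(C)(C)C)C=C(C)[C@@H](O1)[C@@H]2O[Si](C(C)C)(C(C)C)C(C)C | intermediate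
17 | 4β,9α-dihydroxy-4α-isopropyl-1β,8-dimethyl-10β-(TIPS-oxy)-5α-H-hydroazul-7-en-6-one | C[C@]12CC[C@@](O)(C(C)C)[C@@H]1C(=O)C=C(C)[C@@H](O)[C@@H]2O[Si](C(C)C)(C(C)C)C(C)C | intermediate
18 | 4β-hydroxy-4α-isopropyl-1β,8-dimethyl-10β-(TIPS-oxy)-5α-H-hydroazul-7-ene-6,9-dione | C[C@]12CC[C@@](O)(C(C)C)[C@@H]1C(=O)C=C(C)C(=O)[C@@H]2O[Si](C(C)C)(C(C)C)C(C)C | intermediate
19 | 4β,6α-dihydroxy-4α-isopropyl-1β,8-dimethyl-10β-(TIPS-oxy)-5α-H-hydroazul-7-en-9-one | C[C@]12CC[C@@](O)(C(C)C)[C@@H]1[C@@H](O)C=C(C)C(=O)[C@@H]2O[Si](C(C)C)(C(C)C)C(C)C | intermediate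
20 | 6α-(4-methoxybenzoyl) ester of 19 | C[C@]12CC[C@@](O)(C(C)C)[C@@H]1[C@@H](OC(=O)c1ccc(OC)cc1)C=C(C)C(=O)[C@@H]2O[Si](C(C)C)(C(C)C)C(C)C | intermediate
21 | CNP0299970.1, (1S,4R,5S,6S,10R)-4,10-dihydroxy-4-isopropyl-1,8-dimethyl-9-oxohydroazul-7-en-6-yl 4-methoxybenzoate | COc1ccc(C(=O)O[C@H]2C=C(C)C(=O)[C@H](O)[C@@]3(C)CC[C@@](O)(C(C)C)[C@H]23)cc1 | target

**Step count and risks**

Total step count: 14. Longest linear sequence: 13 (steps 1–5 and 7–14; step 6 is the one-step side branch).

Steps most likely to fail: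

1. Step 7 (Proposed new method). Silyl transfer from the furanium ion to the enolate oxygen, or proton loss, may outrun ring closure, and facial control at C10 may be poor. Fallback with known reactions, from 9 back to 19:
   - Sc(OTf)3-catalysed Friedel–Crafts opening of 9 by 3-methylfuran at its C2 should give the furyl carbinol silyl ether F1.
   - Oxidative furan opening (mCPBA, CH2Cl2, 0 °C) should give the (Z)-keto-enal F2.
   - The β-keto sulfone carbanion should add to the aldehyde (Et3N, intramolecular aldol) and the product close to the bridged hemiketal F3; O-silylation (TBSOTf, 2,6-lutidine) then gives the C9 silyl ketal F4.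
   - SmI2/MeOH gives the trans-fused ketone F5, and iPrMgCl/CeCl3 the tertiary alcohol F6.
   - Aqueous AcOH releases the C9 ketone and the 6α-hydroxyl, i.e. diol 19; steps 10–12 are then not needed.

2. Step 8. β-Elimination of the bridging oxygen from the samarium enolate, or protonation on the endo face (cis fusion), may compete. Fallback, from 13 back to 15: the enolate is trapped as it forms (SmI2, then TMSCl, −78 °C) as the trimethylsilyl enol ether F7, which is isolated and protonated under reagent control with a Lewis-acid-assisted chiral Brønsted acid ((R)-BINOL·SnCl4, toluene, −78 °C), so that the proton donor and not the substrate decides the face.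

3. Step 9. Enolisation of the hindered ketone or β-hydride reduction by the isopropyl metal may outrun addition. Fallback, from 15 back to 16: addition of 2-propenyllithium/CeCl3 (no β-hydrogen, smaller) should give the isopropenyl carbinol F8; homogeneous hydrogenation (H2, RhCl(PPh3)3, benzene) should then reduce the 1,1-disubstituted alkene only and give 16.

**Further compounds**

F1 | step 7 | 3-methyl-3-[(3-methylfuran-2-yl)(triisopropylsilyloxy)methyl]-2-(phenylsulfonyl)cyclopentan-1-one (epimers at the sulfonyl carbon) | C[C@@]1(CCC(=O)C1S(=O)(=O)c1ccccc1)[C@@H](O[Si](C(C)C)(C(C)C)C(C)C)c1occc1C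
F2 | step 7 | (Z)-keto-enal from furan opening of F1 | C[C@@]1(CCC(=O)C1S(=O)(=O)c1ccccc1)[C@@H](O[Si](C(C)C)(C(C)C)C(C)C)C(=O)/C(C)=C\C=O
F3 | step 7 | bridged hemiketal: 6α,9α-epoxy-9β-hydroxy-5β-(phenylsulfonyl)-10β-(TIPS-oxy)-1β,8-dimethylhydroazul-7-en-4-one | C[C@]12CCC(=O)[C@@]1(S(=O)(=O)c1ccccc1)[C@@H]1C=C(C)[C@@](O)(O1)[C@@H]2O[Si](C(C)C)(C(C)C)C(C)C
F4 | step 7 | 9β-(TBS-oxy) ketal of F3 | C[C@]12CCC(=O)[C@@]1(S(=O)(=O)c1ccccc1)[C@@H]1C=C(C)[C@@](O[Si](C)(C)C(C)(C)C)(O1)[C@@H]2O[Si](C(C)C)(C(C)C)C(C)C
F5 | step 7 | desulfonylated trans-fused ketone (5α-H) from F4 | C[C@]12CCC(=O)[C@@H]1[C@@H]1C=C(C)[C@@](O[Si](C)(C)C(C)(C)C)(O1)[C@@H]2O[Si](C(C)C)(C(C)C)C(C)C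
F6 | step 7 | 4β-hydroxy-4α-isopropyl adduct of F5 | C[C@]12CC[C@@](O)(C(C)C)[C@@H]1[C@@H]1C=C(C)[C@@](O[Si](C)(C)C(C)(C)C)(O1)[C@@H]2O[Si](C(C)C)(C(C)C)C(C)C
F7 | step 8 | trimethylsilyl enol ether (C4=C5) of 15 | C[C@]12CCC(O[Si](C)(C)C)=C1[C@]1(O[Si](C)(C)C(C)(C)C)C=C(C)[C@@H](O1)[C@@H]2O[Si](C(C)C)(C(C)C)C(C)C
F8 | step 9 | 4β-hydroxy-4α-(prop-1-en-2-yl) analogue of 16 | C[C@]12CC[C@@](O)(C(C)=C)[C@@H]1[C@]1(O[Si](C)(C)C(C)(C)C)C=C(C)[C@@H](O1)[C@@H]2O[Si](C(C)C)(C(C)C)C(C)C
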